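The dihydrofuran ring (O1–C2–C3–C3a–C7a) is traced back to the six-membered pyranone ring of a flavanone, in which the future C3-methyl carbon is still the ring carbonyl C4, placed between C3 and the arene carbon C4a (the later C3a). The key step, an iodine(III)-mediated oxidative 1,2-aryl shift, moves C4a from C4 to C3: in one operation it forms the C3–C3a bond, pushes C4 out of the ring as an ester (later reduced to CH3) and sets the 2,3-trans relationship from the C2 stereocentre. The precursor is (S)-7-pivaloyloxy-3′,4′,5′-trimethoxyflavanone, made by asymmetric conjugate arylation of a chromone; the allyl group is introduced last by O-allylation and Claisen rearrangement.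

Key step: step 3

Assumption: the Pd/pyridine-oxazoline conjugate arylation is taken to show the same facial sense on chromones as on carbocyclic enones, so that (R)-t-BuPyOx leads to the (2S)-flavanone; should the sense prove opposite, the antipodal ligand is used without other change.

Step 1
Reactants: 1 7-hydroxy-4H-chromen-4-one; 2 pivaloyl chloride
Product: 3 4-oxo-4H-chromen-7-yl pivalate
Conditions: PivCl, Et3N, DMAP (cat.), CH2Cl2, 0 °C → rt
Reagents that add atoms: pivaloyl chloride CC(C)(C)C(=O)Cl
Why: DMAP-catalysed O-acylation of the phenol (nucleophilic acyl substitution) installs an ester that should survive cationic Pd(II) and acidic orthoformate, keeps the phenol safe from iodine(III), and is removed without a separate step by LiAlH4 in step 4.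

Step 2
Reactants: 3 4-oxo-4H-chromen-7-yl pivalate; 4 3,4,5-trimethoxyphenylboronic acid
Product: 5 (S)-4-oxo-2-(3,4,5-trimethoxyphenyl)chroman-7-yl pivalate
Conditions: Pd(OCOCF3)2 (5 mol %), (R)-t-BuPyOx (6 mol %), NH4PF6 (30 mol %), H2O (5 equiv), ClCH2CH2Cl, 60 °C
Reagents that add atoms: 3,4,5-trimethoxyphenylboronic acid COc1cc(B(O)O)cc(OC)c1OC
Why: Pd(II)-catalysed asymmetric conjugate addition of an arylboronic acid (transmetalation, enantio-determining insertion of the chromone C2=C3 bond into the aryl–Pd bond, protonolysis of the Pd enolate by water), in which the chiral pyridine-oxazoline ligand selects the face of C2 and so sets the (S) centre, while the phosphine-free Pd(II) manifold leaves the aryl ester untouched.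

Step 3
Reactants: 5 (S)-4-oxo-2-(3,4,5-trimethoxyphenyl)chroman-7-yl pivalate; 6 trimethyl orthoformate
Product: 9 methyl (2S,3S)-6-(pivaloyloxy)-2-(3,4,5-trimethoxyphenyl)-2,3-dihydrobenzofuran-3-carboxylate, via enol ether 7 (not isolated), via iodane ketal 8 (not isolated)
Conditions: PhI(OAc)2 (1.1 equiv), conc. H2SO4 (cat.), HC(OMe)3, 0 °C → rt; aq. NaHCO3 work-up
Reagents that add atoms: trimethyl orthoformate COC(OC)OC; water O
Why: Acid and orthoformate convert the ketone into enol ether 7, whose C3 is attacked by the iodine(III) electrophile anti to the C2 aryl group while methanol adds at C4 to give iodane ketal 8; the C4–C4a bond, antiperiplanar to the C3–I bond, then migrates to C3 with loss of iodobenzene, and the dimethoxycarbenium ion left at the extruded carbon is hydrolysed to the methyl ester on work-up. The closest known reaction type is the hypervalent-iodine (or thallium(III)) oxidative ring contraction of flavanones and related cyclic aryl ketones in trimethyl orthoformate. The five-membered ring is closed not by a cyclisation but by the 1,2-shift of arene carbon C4a from C4 to C3 through a phenonium-type bridged transition state, so the C3–C3a bond forms as the C4–C4a bond breaks. The new C3 stereocentre is controlled by the C2 stereocentre: the iodane enters trans to the aryl group and is displaced with inversion, which places the ester carbon trans to the aryl group, also the thermodynamically preferred arrangement, while C2 itself is not touched. The step needs migration of the A-ring carbon rather than of the C2 aryl group (isoflavone pathway) and oxidation of the enol ether rather than of the trimethoxyarene; the first is secured by ketalisation at C4 (the shift leaves a dialkoxy-stabilised cation) and by O1 ortho to C4a, the second by the far higher nucleophilicity of the enol ether.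

Step 4
Reactants: 9 methyl (2S,3S)-6-(pivaloyloxy)-2-(3,4,5-trimethoxyphenyl)-2,3-dihydrobenzofuran-3-carboxylate
Product: 10 (2S,3R)-3-(hydroxymethyl)-2-(3,4,5-trimethoxyphenyl)-2,3-dihydrobenzofuran-6-ol
Conditions: LiAlH4 (excess), THF, 0 °C → rt; aq. Rochelle salt
Reagents that add atoms: none
Why: Hydride reduction of the methyl ester to the primary alcohol with simultaneous reductive cleavage of the aryl pivalate should give the phenol-alcohol without touching either stereocentre (the descriptor at C3 changes only because of the priority rules).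

Step 5
Reactants: 10 (2S,3R)-3-(hydroxymethyl)-2-(3,4,5-trimethoxyphenyl)-2,3-dihydrobenzofuran-6-ol; 11 allyl bromide
Product: 12 [(2S,3R)-6-(allyloxy)-2-(3,4,5-trimethoxyphenyl)-2,3-dihydrobenzofuran-3-yl]methanol
Conditions: allyl bromide (1.2 equiv), K2CO3, acetone, reflux
Reagents that add atoms: allyl bromide C=CCBr
Why: Williamson etherification under carbonate base is chemoselective for the phenoxide over the un-ionised primary alcohol.

Step 6
Reactants: 12 [(2S,3R)-6-(allyloxy)-2-(3,4,5-trimethoxyphenyl)-2,3-dihydrobenzofuran-3-yl]methanol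
Product: 14 (2S,3S)-6-(allyloxy)-3-methyl-2-(3,4,5-trimethoxyphenyl)-2,3-dihydrobenzofuran, via mesylate 13 (not isolated)
Conditions: MsCl, Et3N, THF, 0 °C; then LiEt3BH (excess), THF, 0 °C → rt
Reagents that add atoms: none
Why: Sulfonylation of the primary alcohol followed by direct SN2 hydride displacement with the strongly nucleophilic triethylborohydride (alcohol deoxygenation) should turn CH2OH into CH3 faster than any aryl-assisted ionisation, and no stereocentre takes part.

Step 7
Reactants: 14 (2S,3S)-6-(allyloxy)-3-methyl-2-(3,4,5-trimethoxyphenyl)-2,3-dihydrobenzofuran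
Product: 16 (2S,3S)-5-allyl-3-methyl-2-(3,4,5-trimethoxyphenyl)-2,3-dihydrobenzofuran-6-ol, via ortho-dienone 15 (not isolated)
Conditions: PhNEt2, 190 °C, sealed tube, Ar
Reagents that add atoms: none
Why: Aromatic Claisen rearrangement ([3,3]-sigmatropic shift to ortho-dienone 15, then tautomerisation) should deliver the allyl group to C5, the ortho position para to O1 and remote from the ring fusion, rather than to C7, which is flanked by both oxygens, as is usual for allyl ethers of phenols with a meta oxygen in a fused five-membered ring; no stereocentre is involved.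

Compound list
1 | 7-hydroxy-4H-chromen-4-one | O=c1ccoc2cc(O)ccc12 | starting material
2 | pivaloyl chloride | CC(C)(C)C(=O)Cl | starting material
3 | 4-oxo-4H-chromen-7-yl pivalate | O=c1ccoc2cc(OC(=O)C(C)(C)C)ccc12 | intermediate
4 | 3,4,5-trimethoxyphenylboronic acid | COc1cc(B(O)O)cc(OC)c1OC | starting material
5 | (S)-4-oxo-2-(3,4,5-trimethoxyphenyl)chroman-7-yl pivalate | O=C1C[C@@H](c2cc(OC)c(OC)c(OC)c2)Oc2cc(OC(=O)C(C)(C)C)ccc12 | intermediate
6 | trimethyl orthoformate | COC(OC)OC | starting material
7 | (S)-4-methoxy-2-(3,4,5-trimethoxyphenyl)-2H-chromen-7-yl pivalate (enol ether) | COC1=C[C@@H](c2cc(OC)c(OC)c(OC)c2)Oc2cc(OC(=O)C(C)(C)C)ccc12 | intermediate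
8 | (2R,3R)-3-[acetoxy(phenyl)-λ3-iodanyl]-4,4-dimethoxy-2-(3,4,5-trimethoxyphenyl)chroman-7-yl pivalate (iodine trans to the aryl group) | COC1(OC)[C@H](I(c3ccccc3)OC(C)=O)[C@@H](c3cc(OC)c(OC)c(OC)c3)Oc2cc(OC(=O)C(C)(C)C)ccc12 | intermediate
9 | methyl (2S,3S)-6-(pivaloyloxy)-2-(3,4,5-trimethoxyphenyl)-2,3-dihydrobenzofuran-3-carboxylate (2,3-trans) | CC(C)(C)C(=O)Oc1ccc2c(c1)O[C@H](c1cc(OC)c(OC)c(OC)c1)[C@H]2C(=O)OC | intermediate
10 | (2S,3R)-3-(hydroxymethyl)-2-(3,4,5-trimethoxyphenyl)-2,3-dihydrobenzofuran-6-ol | Oc1ccc2c(c1)O[C@H](c1cc(OC)c(OC)c(OC)c1)[C@H]2CO | intermediate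
11 | allyl bromide | C=CCBr | starting material
12 | [(2S,3R)-6-(allyloxy)-2-(3,4,5-trimethoxyphenyl)-2,3-dihydrobenzofuran-3-yl]methanol | C=CCOc1ccc2c(c1)O[C@H](c1cc(OC)c(OC)c(OC)c1)[C@H]2CO | intermediate
13 | [(2S,3R)-6-(allyloxy)-2-(3,4,5-trimethoxyphenyl)-2,3-dihydrobenzofuran-3-yl]methyl methanesulfonate | C=CCOc1ccc2c(c1)O[C@H](c1cc(OC)c(OC)c(OC)c1)[C@H]2COS(C)(=O)=O | intermediate
14 | (2S,3S)-6-(allyloxy)-3-methyl-2-(3,4,5-trimethoxyphenyl)-2,3-dihydrobenzofuran | C=CCOc1ccc2c(c1)O[C@H](c1cc(OC)c(OC)c(OC)c1)[C@H]2C | intermediate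
15 | (2S,3S)-5-allyl-3-methyl-2-(3,4,5-trimethoxyphenyl)-3,5-dihydrobenzofuran-6(2H)-one (both C5 epimers) | C=CCC1C=C2C(=CC1=O)O[C@H](c1cc(OC)c(OC)c(OC)c1)[C@H]2C | intermediate
16 | (2S,3S)-5-allyl-3-methyl-2-(3,4,5-trimethoxyphenyl)-2,3-dihydrobenzofuran-6-ol | C=CCc1cc2c(cc1O)O[C@H](c1cc(OC)c(OC)c(OC)c1)[C@H]2C | target

Total step count: 7. Longest linear sequence: 7 steps (1 → 16).

Steps most likely to fail

1. Step 3 (key step). The oxidative shift may be diverted: migration of the electron-rich C2 aryl group instead of C4a (leading to an isoflavone), simple dehydrogenation to the flavone, attack of the iodine(III) reagent on the trimethoxyarene, or acid loss of the pivalate followed by phenol oxidation. Fallback, from 5 back to 9: the same contraction would be run as a Wolff rearrangement. Flavanone 5 would be condensed with N,N-dimethylformamide dimethyl acetal (toluene, 90 °C) to (R)-3-[(dimethylamino)methylidene]-4-oxo-2-(3,4,5-trimethoxyphenyl)chroman-7-yl pivalate F1, which with p-toluenesulfonyl azide (MeCN, rt) should undergo deformylative diazo transfer to (R)-3-diazo-4-oxo-2-(3,4,5-trimethoxyphenyl)chroman-7-yl pivalate F2. Irradiation (350 nm, MeOH/THF, rt) should expel nitrogen with shift of C4a to the carbene carbon, giving the ring-contracted ketene (R)-3-(oxomethylidene)-2-(3,4,5-trimethoxyphenyl)-2,3-dihydrobenzofuran-6-yl pivalate F3, which methanol traps. Protonation anti to the aryl group is expected to favour the cis ester methyl (2S,3R)-6-(pivaloyloxy)-2-(3,4,5-trimethoxyphenyl)-2,3-dihydrobenzofuran-3-carboxylate F4, which catalytic DBU (CH2Cl2, rt) should equilibrate to trans ester 9.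

2. Step 2. The conjugate arylation may be slow with this 3,5-disubstituted electron-rich boronic acid (protodeboronation competing) or may give insufficient enantioselectivity on the chromone. Fallback, from 3 back to 5: enantioselective C–C bond formation is replaced by resolution. Non-selective arylation of 3 with 4 (Pd(OCOCF3)2, 2,2′-bipyridine, NH4PF6, H2O, ClCH2CH2Cl, 60 °C) should give racemic 4-oxo-2-(3,4,5-trimethoxyphenyl)chroman-7-yl pivalate F5. Kinetic resolution by asymmetric transfer hydrogenation (Ru(II)–TsDPEN catalyst, HCO2H/Et3N, EtOAc, rt), using the catalyst antipode that reduces the (2R)-ketone faster, should convert that enantiomer into (2R,4R)-4-hydroxy-2-(3,4,5-trimethoxyphenyl)chroman-7-yl pivalate F6. Unreacted (S)-5 would then be separated by chromatography.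

3. Step 7. The allyl group may migrate in part to C7, or the long heating may erode the trans arrangement. Fallback, from 14 back to 16: the ortho-selective sigmatropic shift is replaced by electrophilic substitution para to O1 followed by cross-coupling. The O-allyl group of 14 would be removed (Pd(PPh3)4 cat., morpholine, THF, rt) to give (2S,3S)-3-methyl-2-(3,4,5-trimethoxyphenyl)-2,3-dihydrobenzofuran-6-ol F7. NBS (MeCN, −20 °C) should brominate the free phenol ring at C5, ortho to OH and para to O1, in preference to the hindered C7 and to the less activated trimethoxyarene, giving (2S,3S)-5-bromo-3-methyl-2-(3,4,5-trimethoxyphenyl)-2,3-dihydrobenzofuran-6-ol F8. Stille coupling with allyltributylstannane (Pd(PPh3)4, DMF, 90 °C) should then give 16.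

Further compounds
F1 | step 3 | (R)-3-[(dimethylamino)methylidene]-4-oxo-2-(3,4,5-trimethoxyphenyl)chroman-7-yl pivalate | O=C1C(=CN(C)C)[C@@H](c2cc(OC)c(OC)c(OC)c2)Oc2cc(OC(=O)C(C)(C)C)ccc12
F2 | step 3 | (R)-3-diazo-4-oxo-2-(3,4,5-trimethoxyphenyl)chroman-7-yl pivalate | O=C1C(=[N+]=[N-])[C@@H](c2cc(OC)c(OC)c(OC)c2)Oc2cc(OC(=O)C(C)(C)C)ccc12
F3 | step 3 | (R)-3-(oxomethylidene)-2-(3,4,5-trimethoxyphenyl)-2,3-dihydrobenzofuran-6-yl pivalate | O=C=C1c2ccc(OC(=O)C(C)(C)C)cc2O[C@@H]1c1cc(OC)c(OC)c(OC)c1
F4 | step 3 | methyl (2S,3R)-6-(pivaloyloxy)-2-(3,4,5-trimethoxyphenyl)-2,3-dihydrobenzofuran-3-carboxylate (2,3-cis) | CC(C)(C)C(=O)Oc1ccc2c(c1)O[C@H](c1cc(OC)c(OC)c(OC)c1)[C@@H]2C(=O)OC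
F5 | step 2 | rac-4-oxo-2-(3,4,5-trimethoxyphenyl)chroman-7-yl pivalate | O=C1CC(c2cc(OC)c(OC)c(OC)c2)Oc2cc(OC(=O)C(C)(C)C)ccc12
F6 | step 2 | (2R,4R)-4-hydroxy-2-(3,4,5-trimethoxyphenyl)chroman-7-yl pivalate (2,4-cis) | O[C@@H]1C[C@H](c2cc(OC)c(OC)c(OC)c2)Oc2cc(OC(=O)C(C)(C)C)ccc12
F7 | step 7 | (2S,3S)-3-methyl-2-(3,4,5-trimethoxyphenyl)-2,3-dihydrobenzofuran-6-ol | Oc1ccc2c(c1)O[C@H](c1cc(OC)c(OC)c(OC)c1)[C@H]2C
F8 | step 7 | (2S,3S)-5-bromo-3-methyl-2-(3,4,5-trimethoxyphenyl)-2,3-dihydrobenzofuran-6-ol | Brc1cc2c(cc1O)O[C@H](c1cc(OC)c(OC)c(OC)c1)[C@H]2C
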